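I had 4 shares to give and one best flask to name, so I began with a ledger of the substrate, the smallest charge.

| flask | substrate | second nucleophile | solid first nucleophile | remark | time |
|---|---|---|---|---|---|
| Sunday's | 0.020 M | 1.1 equiv | 2 equiv | run made earlier |  |
| Friday's | 0.020 M | 1.1 equiv | 1.3 equiv | run made earlier |  |
| Saturday's | 0.020 M | 1.1 equiv | 3 equiv | run made earlier |  |
| dawn | 0.020 M | 1.10 equiv | 2.00 equiv | everything together at the start | 6.0 d |
| summer | 0.020 M (fed, over 25 h) | 1.10 equiv | 2.00 equiv | all else is in the flask from the start; the feed brings no volume worth counting | 6.0 d |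
| spring | 0.020 M | 1.10 equiv (fed, over 4.0 d) | 2.00 equiv | all else is in the flask from the start; the feed brings no volume worth counting | 6.0 d |
| noon | 0.020 M (fed, over 4.0 d) | 1.10 equiv | 2.00 equiv | all else is in the flask from the start; the feed brings no volume worth counting | 6.0 d |

| run | time / d | target / % | other capture product / % | substrate / % |
|---|---|---|---|---|
| Sunday's | 0.833 | 0 | 33 | 12 |
| Sunday's | 1.67 | 0 | 40 | 2 |
| Sunday's | 2.50 | 0 | 47 | 1 |
| Sunday's | 3.00 | 3 | 44 | 0 |
| Sunday's | 4.00 | 2 | 43 | 0 |
| Sunday's | 5.00 | 5 | 48 | 0 |
| Sunday's | 6.00 | 4 | 46 | 1 |
| Friday's | 1.04 | 2 | 38 | 9 |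
| Friday's | 2.08 | 3 | 42 | 0 |
| Friday's | 3.00 | 3 | 39 | 0 |
| Friday's | 4.00 | 3 | 44 | 0 |
| Friday's | 5.00 | 5 | 45 | 0 |
| Friday's | 6.00 | 3 | 49 | 0 |
| Friday's | 8.00 | 3 | 43 | 0 |
| Saturday's | 0.417 | 1 | 18 | 33 |
| Saturday's | 1.04 | 0 | 38 | 10 |
| Saturday's | 2.08 | 1 | 44 | 0 |
| Saturday's | 3.00 | 3 | 45 | 0 |
| Saturday's | 4.00 | 0 | 40 | 3 |
| Saturday's | 6.00 | 2 | 46 | 3 |
| Saturday's | 8.00 | 3 | 46 | 0 |

(readings scatter by 2 percentage points)

- the analysis behind the earlier runs scatters by 2 percentage points, standard deviation
- at the start none of the solid first nucleophile is in solution

1. the best flask by share of target in target plus other capture product; "all alike" if 1.5 percentage points covers them all (dawn / summer / spring / noon / all alike)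
2. share of target in target plus other capture product at the end, dawn
3. share of target in target plus other capture product at the end, summer
4. share of target in target plus other capture product at the end, spring
5. share of target in target plus other capture product at the end, noon

I took the 5 readings from 5.00 d to 6.00 d in the earlier runs. As fractions of the substrate charged, other capture product averaged 46.8%, substrate 0.800% and target 3.80%. The books therefore closed on a remainder of 48.6% that no reading counted.

The target readings showed no trend beyond the scatter between 1.3 equiv and 3 equiv of solid first nucleophile, so I froze that figure. The target tally, the amount of target standing near the end, taken as one fixed amount whatever the recipe, falls as a fraction when more substrate is charged. The selectivity is then the tally divided by the tally plus other capture product, and a recipe moves it through other capture product. For dawn this gave me 7.51%. The runs held no fed flask, so I had no figure for other capture product in summer, spring or noon.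

The forecast said all alike: dawn 6% (4% to 8%), summer 6% (3.5% to 10%), spring 6% (3% to 15%) and noon 6% (3.5% to 11%). Its ground was “Nothing in the data shows that the partition depends on concentration”. My dawn figure stood above its centre, though inside its range.

The best flask was noon at 22.0%, with summer at 12.8%, dawn at 8.65% and spring at 6.72%. At 6.00 d, target stood at 4.27%, 4.36%, 4.18% and 4.28% in dawn, summer, spring and noon, while other capture product stood at 45.1%, 29.9%, 58.0% and 15.2%. The tally with noon's other capture product gives 20.0%.

    second nucleophile + intermediate → other capture product (k = 4.24 L mol⁻¹ h⁻¹)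
    solid first nucleophile ⇌ first nucleophile, rate k2*(cs2 - [first nucleophile]) while solid is left; crystals form when [first nucleophile] > cs2 (solubility = 1.00 mM, k = 0.00680 h⁻¹)
    substrate → intermediate (k = 0.0989 h⁻¹)
    second nucleophile → decomposed reagent (k = 0.0251 h⁻¹)
    first nucleophile + intermediate → target (k = 9.42 L mol⁻¹ h⁻¹)
    second nucleophile ⇌ dormant form (K = 27.0, k = 0.0223 h⁻¹)

The neighbour repeats noon with 0.034 M of substrate, so I reckoned the tally at 2.24% of its charge, and with its 19.2% of other capture product that reckoning gives a selectivity of 10.4%. The simulation gives 2.62% of target and a share of 12.0%.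

Readings and results are simulated for substances that don't exist.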